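All runs stem from a simulated flask on assumed constants, and the scatter is random.

Amounts first: target and isomer of the product together count the substrate already spent, so the rest of the charge is, side product apart, the substrate still to react. We want that rest at the moment beta is heated.

| setting | green | grey | teal | beta | gamma | epsilon | delta |
|---|---|---|---|---|---|---|---|
| substrate | 0.12 M | 0.18 M | 0.24 M | 0.24 M | 0.24 M | 0.24 M | 0.24 M |
| reagent | 1.2 equiv | 1.2 equiv | 2.4 equiv | 1.20 equiv | 1.20 equiv | 1.20 equiv | 1.20 equiv |
| temperature | 75 °C | 110 °C | 75 °C |  | 80 °C | 140 °C | 110 °C |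
| remark | run made earlier | run made earlier | run made earlier | at 80 °C until 10 h, from then on at 140 °C |  |  |  |
| time |  |  |  | 30 h | 30 h | 30 h | 30 h |

- percentages count the substrate that a species holds: one side product counts as two
- the numbers in the tables scatter by 0.5 percentage points (one standard deviation)

| run | time / h | target / % | isomer of the product / % |
|---|---|---|---|
| green | 6.00 | 9.2 | 40.5 |
| green | 12.0 | 13.4 | 58.3 |
| green | 20.0 | 14.5 | 70.1 |
| green | 25.0 | 14.3 | 72.9 |
| green | 30.0 | 16.8 | 76.1 |
| grey | 1.33 | 21.6 | 62.1 |
| grey | 2.50 | 24.0 | 69.7 |
| grey | 5.00 | 24.8 | 72.4 |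
| grey | 6.00 | 25.0 | 72.4 |
| teal | 2.50 | 15.5 | 20.1 |
| teal | 5.00 | 23.8 | 34.4 |
| teal | 8.00 | 30.8 | 44.0 |
| teal | 15.0 | 36.6 | 53.9 |
| teal | 30.0 | 39.9 | 59.9 |

(readings scatter by 0.5 percentage points)

1. the best flask by share of target in all that became target or isomer of the product or side product; "all alike" if 1.5 percentage points covers them all (beta / gamma / epsilon / delta / all alike)
2. share of target in all that became target or isomer of the product or side product, beta
3. share of target in all that became target or isomer of the product or side product, gamma
4. share of target in all that became target or isomer of the product or side product, epsilon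
5. share of target in all that became target or isomer of the product or side product, delta

Read the teal table row by row, taking the rest at each time and turning it into a half-life. The row at 5.00 h leaves 41.8%, which gives 3.97 h, the half-life of unspent substrate. The row at 8.00 h gives 4.02 h and the row at 15.0 h gives 4.42 h, so as a reading the half-life changes little over these rows.

Green, at the same temperature with less substrate and less reagent, reads 6.05 h in its first row, which is longer. Beta is charged with 0.288 M of reagent against 0.576 M in teal, but its cold stage stands at 80 °C against 75 °C. We take these two differences to pull opposite ways, so we use teal's half-life as it stands.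

Our own count is then 2.52 half-lives up to the change at 10 h. That leaves 17.5% of the substrate to react hot, and we call this the hot part. If cold and hot substrate each keep the share of their own flask, beta lies the hot part of the way from gamma to epsilon.

The forecast names delta as best, with 27.9% for beta, 27.5% for gamma, 28.9% for epsilon and 29.2% for delta, and it reasons: “Beta does most of its conversion at 80 °C, so it tracks gamma.” Our rule, put on its gamma and epsilon, gives 27.7% for beta, under its own figure.

Epsilon comes out best at 33.3%, with delta at 26.6%, beta at 25.0% and gamma at 23.0%.

    reagent + loose pair → isomer of the product (k = 1200 L mol⁻¹ h⁻¹, Ea = 67.0 kJ mol⁻¹)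
    substrate ⇌ tight pair (K = 0.00320, k = 0.530 h⁻¹, Ea = 101 kJ mol⁻¹, ΔH = 3.00 kJ mol⁻¹)
    reagent + tight pair → target (k = 150 L mol⁻¹ h⁻¹, Ea = 78.0 kJ mol⁻¹)
    tight pair ⇌ loose pair (K = 1.10, k = 130 h⁻¹, Ea = 88.0 kJ mol⁻¹, ΔH = −15.0 kJ mol⁻¹)
    substrate + tight pair → side product (k = 9.90 L mol⁻¹ h⁻¹, Ea = 86.0 kJ mol⁻¹)
    (constants at 80 °C)

At 10.0 h, the change of temperature, beta held 13.7% of its substrate, the limiting reagent, beside the 17.5% we counted. The rule on the flasks' own shares gives 24.8% for beta, which stands at 25.0%. Counted over 15.0 h, the same half-life leaves gamma 7.29% of its substrate, and gamma held 6.34%.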